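**Retrosynthetic overview**

1. Numbering as in terpenoids: ring A = C1–C5/C10 (C4 = CMe2), ring B = C5–C10 (C8 = carbinol carbon, C9 = side-chain carbon). The SMILES is read as the cis-fused decalin, with H-5, CH3-10, CH3-8 and the C9 chain on one face and 8-OH on the other.
2. First disconnection, C11–C12: (2E,6E)-farnesyl bromide plus a bicyclic C11 phenyl sulfone. The sulfonyl group is a temporary activator and is removed reductively in the last step.
3. Key disconnection, C2–C3 of ring A: ring-closing metathesis joins the CH of an allyl group on quaternary C10 (C1–C2) to the CH of a 1,1-dimethylallyl group on C5 (C4–C3); the alkene is then hydrogenated.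
4. Enabling feature: C3 sits directly on the quaternary CMe2 carbon C4, and C2 is one CH2 (C1) away from the quaternary ring-fusion carbon C10. Each can therefore be carried by ring B as the inner carbon of a terminal alkene, and the cis ring fusion puts both arms on the same face of ring B.
5. Ring order: ring B first (steps 1–2), then its four stereocenters are set on the monocycle (C5 by catalyst control; C10, C9 and C8 by substrate control), and ring A last (step 10).

Key step: step 10

Remark: 3,3-dimethylpent-4-enal is taken as a catalogue aldehyde; if it must be made, Claisen rearrangement of prenyl vinyl ether gives it.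

**Route**

Step 1
Reactants: 1 3,3-dimethylpent-4-enal; 2 but-3-en-2-one
Product: 3 (2R)-2-(2-methylbut-3-en-2-yl)-5-oxohexanal
Conditions: (R)-2-[methoxy(diphenyl)methyl]pyrrolidine (5 mol %), ethyl 3,4-dihydroxybenzoate (20 mol %), neat, 4 °C
Reagents that add atoms: none
Why: Enamine-catalysed Michael addition, in which the (E)-enamine of 1 should add to 2 from the face not shielded by the CPh2OMe group of the (R)-catalyst and so set the future C5 as (R).

Step 2
Reactants: 3 (2R)-2-(2-methylbut-3-en-2-yl)-5-oxohexanal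
Product: 5 (4S)-4-(2-methylbut-3-en-2-yl)cyclohex-2-en-1-one, via aldol adduct 4 (not isolated)
Conditions: LiOH (0.1 equiv), i-PrOH, rt
Reagents that add atoms: none
Why: Intramolecular aldol condensation of the methyl ketone onto the aldehyde closes ring B, and the mild base should leave the stereocenter next to the aldehyde intact because ring closure and dehydration outrun its enolization.

Step 3
Reactants: 5 (4S)-4-(2-methylbut-3-en-2-yl)cyclohex-2-en-1-one
Product: 6 trimethyl{[(3R,4S)-4-(2-methylbut-3-en-2-yl)-3-(prop-2-en-1-yl)cyclohex-1-en-1-yl]oxy}silane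
Conditions: allylMgBr, CuBr·SMe2 (1.1 equiv), TMSCl, THF, −78 °C; Et3N, cold NaHCO3 work-up
Reagents that add atoms: allylmagnesium bromide, C=CC[Mg]Br; chlorotrimethylsilane, C[Si](C)(C)Cl
Why: TMSCl-accelerated conjugate addition of allylcopper with in situ O-silylation fixes the enolate toward C9; allyl should enter trans to the tert-alkyl group, but this center is erased in step 4.

Step 4
Reactants: 6 trimethyl{[(3R,4S)-4-(2-methylbut-3-en-2-yl)-3-(prop-2-en-1-yl)cyclohex-1-en-1-yl]oxy}silane
Product: 7 (4R)-4-(2-methylbut-3-en-2-yl)-3-(prop-2-en-1-yl)cyclohex-2-en-1-one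
Conditions: Pd(OAc)2 (1.05 equiv), MeCN, rt
Reagents that add atoms: none
Why: Saegusa–Ito oxidation, in which the palladium enolate loses the only β-hydrogen (on the allyl-bearing carbon) and regenerates the enone with allyl on the β-carbon; no stereocenter is formed.

Step 5
Reactants: 7 (4R)-4-(2-methylbut-3-en-2-yl)-3-(prop-2-en-1-yl)cyclohex-2-en-1-one
Product: 8 trimethyl{[(3S,4R)-3-methyl-4-(2-methylbut-3-en-2-yl)-3-(prop-2-en-1-yl)cyclohex-1-en-1-yl]oxy}silane
Conditions: MeMgBr, CuBr·SMe2 (5 mol %), TMSCl, HMPA, THF, −78 °C; Et3N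
Reagents that add atoms: methylmagnesium bromide, C[Mg]Br; chlorotrimethylsilane, C[Si](C)(C)Cl
Why: Copper-catalysed, TMSCl-accelerated conjugate addition to the β,β-disubstituted enone should deliver methyl axially and anti to the bulky group on the neighbouring carbon, making quaternary C10 with CH3 trans and allyl cis to that group (the later cis fusion), and the enolate is trapped regiospecifically.

Step 6
Reactants: 8 trimethyl{[(3S,4R)-3-methyl-4-(2-methylbut-3-en-2-yl)-3-(prop-2-en-1-yl)cyclohex-1-en-1-yl]oxy}silane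
Product: 9 (2R,3S,4R)-3-methyl-4-(2-methylbut-3-en-2-yl)-2-[(phenylsulfanyl)methyl]-3-(prop-2-en-1-yl)cyclohexan-1-one
Conditions: PhSCH2Cl, TiCl4, CH2Cl2, −78 °C
Reagents that add atoms: chloromethyl phenyl sulfide, ClCSc1ccccc1
Why: Mukaiyama-type alkylation of the silyl enol ether by the thionium ion; axial attack on the half-chair from the face away from the axial allyl group on C10 and the C5 substituent should place CH2SPh cis to the C10 methyl (C9 configuration).

Step 7
Reactants: 9 (2R,3S,4R)-3-methyl-4-(2-methylbut-3-en-2-yl)-2-[(phenylsulfanyl)methyl]-3-(prop-2-en-1-yl)cyclohexan-1-one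
Product: 10 ({[(1S,2S,3R)-2-methyl-6-methylidene-3-(2-methylbut-3-en-2-yl)-2-(prop-2-en-1-yl)cyclohexyl]methyl}sulfanyl)benzene
Conditions: Zn, CH2Br2, TiCl4, THF/CH2Cl2, 0 °C → rt
Reagents that add atoms: dibromomethane, BrCBr
Why: Takai–Lombardo methylenation, whose non-basic gem-dimetallic reagent should convert the hindered, enolizable ketone to the exocyclic alkene without epimerizing C9 or eliminating thiophenol.

Step 8
Reactants: 10 ({[(1S,2S,3R)-2-methyl-6-methylidene-3-(2-methylbut-3-en-2-yl)-2-(prop-2-en-1-yl)cyclohexyl]methyl}sulfanyl)benzene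
Product: 11 (3R,4R,5S,6R)-4-[(benzenesulfonyl)methyl]-5-methyl-6-(2-methylbut-3-en-2-yl)-5-(prop-2-en-1-yl)-1-oxaspiro[2.5]octane
Conditions: mCPBA (3.2 equiv), NaHCO3, CH2Cl2, −10 → 0 °C
Reagents that add atoms: 3-chloroperbenzoic acid, OOC(=O)c1cccc(Cl)c1
Why: Prilezhaev oxidation takes sulfur to the sulfone and epoxidizes the most electron-rich (1,1-disubstituted) alkene in preference to the two monosubstituted ones; oxygen should enter anti to the adjacent CH2S arm on C9 and the C10 methyl, as in epoxidation of 8(17)-labdenes, which fixes C8.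

Step 9
Reactants: 11 (3R,4R,5S,6R)-4-[(benzenesulfonyl)methyl]-5-methyl-6-(2-methylbut-3-en-2-yl)-5-(prop-2-en-1-yl)-1-oxaspiro[2.5]octane
Product: 12 (1R,2R,3S,4R)-2-[(benzenesulfonyl)methyl]-1,3-dimethyl-4-(2-methylbut-3-en-2-yl)-3-(prop-2-en-1-yl)cyclohexan-1-ol
Conditions: LiBHEt3, THF, 0 °C → rt
Reagents that add atoms: none
Why: SN2 hydride opening of the spiro-epoxide at its CH2 carbon gives the tertiary alcohol with the C8–O bond untouched, so OH keeps the face set in step 8 and the new methyl lies cis to the C9 arm.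

Step 10
Reactants: 12 (1R,2R,3S,4R)-2-[(benzenesulfonyl)methyl]-1,3-dimethyl-4-(2-methylbut-3-en-2-yl)-3-(prop-2-en-1-yl)cyclohexan-1-ol
Product: 13 (1R,2R,4aR,8aS)-1-[(benzenesulfonyl)methyl]-2,5,5,8a-tetramethyl-1,2,3,4,4a,5,8,8a-octahydronaphthalen-2-ol
Conditions: second-generation Grubbs catalyst (5 mol %), CH2Cl2 (0.005 M), 40 °C
Reagents that add atoms: none
Why: Ring-closing olefin metathesis: the ruthenium alkylidene loads on the unhindered allyl terminus (C2) and closes onto the neopentylic vinyl CH (C3) through a ruthenacyclobutane, releasing ethene, so C2=C3 is the ring-closing bond. The closest known reaction type is RCM of 1,7-dienes to cyclohexenes that carry an allylic quaternary carbon. Ring A closes in a six-membered mode between two arms that ring B holds cis (allyl on C10, 1,1-dimethylallyl on C5), helped by the gem-dialkyl effect of C4 and C10. No stereocenter is formed; the cis fusion and the four stereocenters C5, C8, C9 and C10 are carried in from 12, and a trans-fused product cannot arise. The step needs ring closure to outrun intermolecular metathesis and double-bond migration; high dilution, the absence of any other alkene in 12 and the inertness of the free tertiary alcohol and the sulfone toward the catalyst should secure this.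

Step 11
Reactants: 13 (1R,2R,4aR,8aS)-1-[(benzenesulfonyl)methyl]-2,5,5,8a-tetramethyl-1,2,3,4,4a,5,8,8a-octahydronaphthalen-2-ol
Product: 14 (1R,2R,4aR,8aS)-1-[(benzenesulfonyl)methyl]-2,5,5,8a-tetramethyldecahydronaphthalen-2-ol
Conditions: H2 (1 atm), Pd/C (10 wt %), EtOAc, rt
Reagents that add atoms: none
Why: Heterogeneous catalytic hydrogenation of the only alkene, a cis-disubstituted ring olefin; no stereocenter is formed, and the sulfone and tertiary alcohol are inert.

Step 12
Reactants: 14 (1R,2R,4aR,8aS)-1-[(benzenesulfonyl)methyl]-2,5,5,8a-tetramethyldecahydronaphthalen-2-ol; 15 (2E,6E)-farnesyl bromide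
Product: 16 (1R,2R,4aR,8aS)-1-[(3E,7E)-1-(benzenesulfonyl)-4,8,12-trimethyltrideca-3,7,11-trien-1-yl]-2,5,5,8a-tetramethyldecahydronaphthalen-2-ol (both epimers at the sulfone carbon)
Conditions: n-BuLi (2.2 equiv), THF/HMPA, −78 °C; then 15, −78 → −20 °C
Reagents that add atoms: none
Why: SN2 alkylation of the α-sulfonyl carbanion (dianion after O-deprotonation) at C1 of the primary allylic bromide should keep both (E)-alkenes; the new sulfone-bearing stereocenter is irrelevant because step 13 removes it.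

Step 13
Reactants: 16 (1R,2R,4aR,8aS)-1-[(3E,7E)-1-(benzenesulfonyl)-4,8,12-trimethyltrideca-3,7,11-trien-1-yl]-2,5,5,8a-tetramethyldecahydronaphthalen-2-ol
Product: 17 (1R,2R,4aR,8aS)-2,5,5,8a-tetramethyl-1-[(3E,7E)-4,8,12-trimethyltrideca-3,7,11-trien-1-yl]decahydronaphthalen-2-ol
Conditions: sodium amalgam (Na/Hg, 6 % Na), Na2HPO4, MeOH/THF, −20 °C → rt
Reagents that add atoms: none
Why: Reductive desulfonylation by electron transfer (C–S cleavage, then protonation by methanol); the sulfone is homoallylic rather than allylic, so the trisubstituted alkenes should neither migrate nor be reduced.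

**Compound list**

1 | 3,3-dimethylpent-4-enal | O=CCC(C)(C)C=C | starting material
2 | but-3-en-2-one | CC(=O)C=C | starting material
3 | (2R)-2-(2-methylbut-3-en-2-yl)-5-oxohexanal | O=C[C@@H](C(C)(C)C=C)CCC(C)=O | intermediate
4 | (4R)-3-hydroxy-4-(2-methylbut-3-en-2-yl)cyclohexan-1-one (aldol adduct, either carbinol epimer) | O=C1CC(O)[C@@H](C(C)(C)C=C)CC1 | intermediate
5 | (4S)-4-(2-methylbut-3-en-2-yl)cyclohex-2-en-1-one | O=C1C=C[C@@H](C(C)(C)C=C)CC1 | intermediate
6 | trimethyl{[(3R,4S)-4-(2-methylbut-3-en-2-yl)-3-(prop-2-en-1-yl)cyclohex-1-en-1-yl]oxy}silane | C[Si](C)(C)OC1=C[C@H](CC=C)[C@@H](C(C)(C)C=C)CC1 | intermediate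
7 | (4R)-4-(2-methylbut-3-en-2-yl)-3-(prop-2-en-1-yl)cyclohex-2-en-1-one | O=C1C=C(CC=C)[C@@H](C(C)(C)C=C)CC1 | intermediate
8 | trimethyl{[(3S,4R)-3-methyl-4-(2-methylbut-3-en-2-yl)-3-(prop-2-en-1-yl)cyclohex-1-en-1-yl]oxy}silane | C[Si](C)(C)OC1=C[C@@](C)(CC=C)[C@@H](C(C)(C)C=C)CC1 | intermediate
9 | (2R,3S,4R)-3-methyl-4-(2-methylbut-3-en-2-yl)-2-[(phenylsulfanyl)methyl]-3-(prop-2-en-1-yl)cyclohexan-1-one | O=C1[C@H](CSc2ccccc2)[C@@](C)(CC=C)[C@@H](C(C)(C)C=C)CC1 | intermediate
10 | ({[(1S,2S,3R)-2-methyl-6-methylidene-3-(2-methylbut-3-en-2-yl)-2-(prop-2-en-1-yl)cyclohexyl]methyl}sulfanyl)benzene | C=C1[C@H](CSc2ccccc2)[C@@](C)(CC=C)[C@@H](C(C)(C)C=C)CC1 | intermediate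
11 | (3R,4R,5S,6R)-4-[(benzenesulfonyl)methyl]-5-methyl-6-(2-methylbut-3-en-2-yl)-5-(prop-2-en-1-yl)-1-oxaspiro[2.5]octane | C1O[C@]12[C@H](CS(=O)(=O)c3ccccc3)[C@@](C)(CC=C)[C@@H](C(C)(C)C=C)CC2 | intermediate
12 | (1R,2R,3S,4R)-2-[(benzenesulfonyl)methyl]-1,3-dimethyl-4-(2-methylbut-3-en-2-yl)-3-(prop-2-en-1-yl)cyclohexan-1-ol | C[C@]1(CC=C)[C@@H](C(C)(C)C=C)CC[C@@](C)(O)[C@@H]1CS(=O)(=O)c1ccccc1 | intermediate
13 | (1R,2R,4aR,8aS)-1-[(benzenesulfonyl)methyl]-2,5,5,8a-tetramethyl-1,2,3,4,4a,5,8,8a-octahydronaphthalen-2-ol | C[C@]12CC=CC(C)(C)[C@H]1CC[C@@](C)(O)[C@@H]2CS(=O)(=O)c1ccccc1 | intermediate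
14 | (1R,2R,4aR,8aS)-1-[(benzenesulfonyl)methyl]-2,5,5,8a-tetramethyldecahydronaphthalen-2-ol | C[C@]12CCCC(C)(C)[C@H]1CC[C@@](C)(O)[C@@H]2CS(=O)(=O)c1ccccc1 | intermediate
15 | (2E,6E)-farnesyl bromide, (2E,6E)-1-bromo-3,7,11-trimethyldodeca-2,6,10-triene | CC(C)=CCC/C(C)=C/CC/C(C)=C/CBr | starting material
16 | (1R,2R,4aR,8aS)-1-[(3E,7E)-1-(benzenesulfonyl)-4,8,12-trimethyltrideca-3,7,11-trien-1-yl]-2,5,5,8a-tetramethyldecahydronaphthalen-2-ol (both epimers at the sulfone carbon) | CC(C)=CCC/C(C)=C/CC/C(C)=C/CC([C@@H]1[C@@]2(C)CCCC(C)(C)[C@H]2CC[C@@]1(C)O)S(=O)(=O)c1ccccc1 | intermediate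
17 | (1R,2R,4aR,8aS)-2,5,5,8a-tetramethyl-1-[(3E,7E)-4,8,12-trimethyltrideca-3,7,11-trien-1-yl]decahydronaphthalen-2-ol | CC(C)=CCC/C(C)=C/CC/C(C)=C/CC[C@@H]1[C@@]2(C)CCCC(C)(C)[C@H]2CC[C@@]1(C)O | target

**Step count**

Total steps: 13. Longest linear sequence: 13 steps (1 → 17; 2 and 15 enter as side components).

**Steps most likely to fail**

Step 8. Oxygen may be delivered to the wrong face of the exocyclic alkene, since the face opposite the C9 arm also carries the allyl group on C10, and epoxidation of the two vinyl groups may compete.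

Step 5. Conjugate addition at the fully substituted β-carbon next to a tert-alkyl-bearing carbon may be too slow, so that 1,2-addition or deprotonation of the doubly allylic CH2 takes over. The fallback brings in the methyl carbon as a cyclopropane methylene by hydroxyl-directed delivery and opens it reductively. It sets out from 7. Luche reduction (NaBH4, CeCl3·7H2O, MeOH, −78 °C) gives (1S,4R)-4-(2-methylbut-3-en-2-yl)-3-(prop-2-en-1-yl)cyclohex-2-en-1-ol F1, the epimer with hydroxyl trans to the tert-alkyl group; a cis epimer would be recycled by oxidation. Directed Simmons–Smith cyclopropanation on the hydroxyl face (Et2Zn, CH2I2, CH2Cl2, 0 °C) gives (1R,2S,5R,6R)-5-(2-methylbut-3-en-2-yl)-6-(prop-2-en-1-yl)bicyclo[4.1.0]heptan-2-ol F2. Oxidation (Dess–Martin periodinane, CH2Cl2) gives (1R,5R,6R)-5-(2-methylbut-3-en-2-yl)-6-(prop-2-en-1-yl)bicyclo[4.1.0]heptan-2-one F3. Dissolving-metal cleavage of the cyclopropane bond that overlaps with the carbonyl (Li, NH3/THF, −78 °C), followed by silylation of the lithium enolate (TMSCl, Et3N), returns to the route at 8.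

Step 10. The ruthenium carbene may fail to engage the neopentylic vinyl group, so that intermolecular metathesis or migration of the allyl double bond competes. The fallback closes C2–C3 by reductive carbonyl coupling. It sets out from 12. Ozonolysis of both terminal alkenes (O3, CH2Cl2/MeOH, −78 °C; then Me2S) gives 2-[(1S,2R,3R,6S)-2-[(benzenesulfonyl)methyl]-3-hydroxy-1,3-dimethyl-6-(2-methyl-1-oxopropan-2-yl)cyclohexyl]acetaldehyde F4. McMurry coupling (TiCl3, Zn(Cu), DME, reflux, high dilution) then returns to the route at 13.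

**Further compounds**

F1 | step 5 | (1S,4R)-4-(2-methylbut-3-en-2-yl)-3-(prop-2-en-1-yl)cyclohex-2-en-1-ol | O[C@@H]1C=C(CC=C)[C@@H](C(C)(C)C=C)CC1
F2 | step 5 | (1R,2S,5R,6R)-5-(2-methylbut-3-en-2-yl)-6-(prop-2-en-1-yl)bicyclo[4.1.0]heptan-2-ol | O[C@@H]1[C@@H]2C[C@]2(CC=C)[C@@H](C(C)(C)C=C)CC1
F3 | step 5 | (1R,5R,6R)-5-(2-methylbut-3-en-2-yl)-6-(prop-2-en-1-yl)bicyclo[4.1.0]heptan-2-one | O=C1[C@@H]2C[C@]2(CC=C)[C@@H](C(C)(C)C=C)CC1
F4 | step 10 | 2-[(1S,2R,3R,6S)-2-[(benzenesulfonyl)methyl]-3-hydroxy-1,3-dimethyl-6-(2-methyl-1-oxopropan-2-yl)cyclohexyl]acetaldehyde | C[C@]1(CC=O)[C@@H](C(C)(C)C=O)CC[C@@](C)(O)[C@@H]1CS(=O)(=O)c1ccccc1
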